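The route rests on disconnecting the C4–C5 bond of ring A (decalin C1–C10; ring A = C1–C5 plus C10, ring B = C5–C10; C11 = methylene carbon on C4). The feature used is the exocyclic C4=C11 alkene on the quaternary ring-fusion carbon C5, the imprint of an enol carbon adding across a terminal alkyne. In one operation a gold-catalysed 6-exo-dig closure forms C4–C5, closes ring A, sets the cis fusion at C5 and reveals the exocyclic methylene, leaving a C6 ketone that is later excised. The precursor is a ring B tert-butyldimethylsilyl enol ether (C5=C6) bearing a pent-4-ynyl chain on C10, with C8, C9 and C10 already set.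

Key step: step 11

Remarks on the chemistry:
- Atom labels: the decalin numbering of the target is used for every intermediate (C5–C10 = ring B; C1–C4 and C11 = the five chain carbons).
- Assumption: in step 4 the antipode of the chiral ligand is the one that gives the 8S centre; both antipodes are accessible.
- Assumption: the C-silylated chloropentyne of step 9 is a catalogue compound (otherwise one step from 5-chloropent-1-yne with n-BuLi and Me3SiCl).
- Assumption: the methylated ketone of step 5 is carried as a mixture of C5 epimers, and the C6 alcohol of step 12 is drawn as one epimer (OH anti to the C5 methyl); both centres are destroyed later, so their configuration is immaterial.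

Step 1
Reactants: 1 methyl 3-formyl-4-hydroxybenzoate
Product: 2 methyl 3-formyl-4-(methoxymethoxy)benzoate
Conditions: MOMCl, i-Pr2NEt, CH2Cl2, 0 °C → rt
Reagents that add atoms: chloromethyl methyl ether, COCCl
Why: O-alkylation of the phenol (Williamson-type acetal formation) masks the acidic OH, which would otherwise quench the organometallic reagents used later and give the benzylic bromide an o-quinone methide pathway.

Step 2
Reactants: 2 methyl 3-formyl-4-(methoxymethoxy)benzoate
Product: 3 methyl 3-(hydroxymethyl)-4-(methoxymethoxy)benzoate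
Conditions: NaBH4, MeOH, 0 °C
Reagents that add atoms: none
Why: Chemoselective borohydride reduction, since NaBH4 reduces the aryl aldehyde much faster than the aryl methyl ester.

Step 3
Reactants: 3 methyl 3-(hydroxymethyl)-4-(methoxymethoxy)benzoate
Product: 4 methyl 3-(bromomethyl)-4-(methoxymethoxy)benzoate
Conditions: CBr4, PPh3, CH2Cl2, 0 °C
Reagents that add atoms: tetrabromomethane, BrC(Br)(Br)Br
Why: The Appel reaction converts the primary benzylic alcohol into the bromide under neutral conditions that spare the acetal and the ester.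

Step 4
Reactants: 5 2-methylcyclohex-2-en-1-one; 4 methyl 3-(bromomethyl)-4-(methoxymethoxy)benzoate
Product: 7 methyl 3-{[(1R,6S)-1,6-dimethyl-2-oxocyclohexyl]methyl}-4-(methoxymethoxy)benzoate, via bromomagnesium enolate 6 (not isolated)
Conditions: MeMgBr (1.1 equiv), CuBr·SMe2 (cat.), chiral bidentate phosphine ligand (Josiphos-type ferrocenyl diphosphine or TADDOL-derived phosphine–phosphite, cat.), 2-MeTHF, −78 °C; then 4, DMPU, −78 °C → rt
Reagents that add atoms: methylmagnesium bromide, C[Mg]Br
Why: Copper-catalysed asymmetric conjugate addition sets C8 (S) under ligand control, and the tetrasubstituted magnesium enolate is then benzylated at C9 on the face opposite the neighbouring C8 methyl (tandem conjugate addition–enolate alkylation), which places the two methyls cis and makes C9 R.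

Step 5
Reactants: 7 methyl 3-{[(1R,6S)-1,6-dimethyl-2-oxocyclohexyl]methyl}-4-(methoxymethoxy)benzoate
Product: 9 methyl 4-(methoxymethoxy)-3-{[(1R,6S)-1,3,6-trimethyl-2-oxocyclohexyl]methyl}benzoate (C5 epimers), via lithium enolate 8 (not isolated)
Conditions: LiN(i-Pr)2, THF, −78 °C; MeI, −78 → 0 °C
Reagents that add atoms: iodomethane, CI
Why: Kinetic enolate alkylation; C9 is quaternary, so the C10 ketone can only be deprotonated at C5, where methyl iodide installs the future angular methyl.

Step 6
Reactants: 9 methyl 4-(methoxymethoxy)-3-{[(1R,6S)-1,3,6-trimethyl-2-oxocyclohexyl]methyl}benzoate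
Product: 11 methyl 4-(methoxymethoxy)-3-{[(1R,6S)-1,3,6-trimethyl-2-(trifluoromethanesulfonyloxy)cyclohex-2-en-1-yl]methyl}benzoate, via potassium enolate 10 (not isolated)
Conditions: KN(SiMe3)2, THF, −78 → 0 °C; PhNTf2, 0 °C → rt
Reagents that add atoms: N-phenylbis(trifluoromethanesulfonimide), O=S(=O)(N(c1ccccc1)S(=O)(=O)C(F)(F)F)C(F)(F)F
Why: O-sulfonylation of the only possible enolate (C10=C5) gives the tetrasubstituted enol triflate, a routine transformation for 2,2,6-trialkylcyclohexanones.

Step 7
Reactants: 11 methyl 4-(methoxymethoxy)-3-{[(1R,6S)-1,3,6-trimethyl-2-(trifluoromethanesulfonyloxy)cyclohex-2-en-1-yl]methyl}benzoate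
Product: 12 methyl 4-(methoxymethoxy)-3-{[(1R,6S)-1,3,6-trimethylcyclohex-2-en-1-yl]methyl}benzoate
Conditions: Pd(OAc)2 (cat.), PPh3, HCO2H, n-Bu3N, DMF, 60 °C
Reagents that add atoms: none
Why: Palladium-catalysed formate reduction of the enol triflate (oxidative addition, decarboxylation of formate to a palladium hydride, reductive elimination) replaces C10–O by C10–H and keeps the alkene at C5=C10.

Step 8
Reactants: 12 methyl 4-(methoxymethoxy)-3-{[(1R,6S)-1,3,6-trimethylcyclohex-2-en-1-yl]methyl}benzoate
Product: 13 methyl 4-(methoxymethoxy)-3-{[(1R,6S)-1,3,6-trimethyl-4-oxocyclohex-2-en-1-yl]methyl}benzoate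
Conditions: dirhodium tetracaprolactamate Rh2(cap)4 (cat.), t-BuOOH (70% aq.), K2CO3, CH2Cl2, rt
Reagents that add atoms: tert-butyl hydroperoxide, CC(C)(C)OO
Why: Radical-chain allylic C–H oxidation: the selective tert-butylperoxyl radical abstracts the ring allylic C6–H, and the allyl radical is oxygenated at C6 because the other terminus, C10, is shielded by the quaternary C9, giving the C6 enone with C10 as its free β-carbon.

Step 9
Reactants: 13 methyl 4-(methoxymethoxy)-3-{[(1R,6S)-1,3,6-trimethyl-4-oxocyclohex-2-en-1-yl]methyl}benzoate; 14 (5-chloropent-1-yn-1-yl)trimethylsilane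
Product: 17 methyl 3-{[(1R,2R,6S)-4-[(tert-butyldimethylsilyl)oxy]-1,3,6-trimethyl-2-[5-(trimethylsilyl)pent-4-yn-1-yl]cyclohex-3-en-1-yl]methyl}-4-(methoxymethoxy)benzoate, via organomagnesium chloride 15 (not isolated), via magnesium dialkylcuprate 16 (not isolated)
Conditions: 14, Mg, THF, reflux; CuBr·SMe2 (0.5 equiv per RMgCl), THF, −40 °C; then 13, t-BuMe2SiCl, HMPA, −78 → −20 °C; Et3N, aq. NH4Cl/NH3 work-up
Reagents that add atoms: tert-butylchlorodimethylsilane, CC(C)(C)[Si](C)(C)Cl
Why: Chlorosilane-assisted cuprate conjugate addition: the alkyl group adds axially to C10 of the half-chair with the C8 methyl equatorial, anti to the pseudoaxial C9 methyl and trans to the C8 methyl (10R), and O-silylation of the enolate fixes the enol ether at C5=C6; the alkyne is carried as its C-silyl derivative because a free terminal C–H would quench the organometallic.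

Step 10
Reactants: 17 methyl 3-{[(1R,2R,6S)-4-[(tert-butyldimethylsilyl)oxy]-1,3,6-trimethyl-2-[5-(trimethylsilyl)pent-4-yn-1-yl]cyclohex-3-en-1-yl]methyl}-4-(methoxymethoxy)benzoate
Product: 18 methyl 3-{[(1R,2R,6S)-4-[(tert-butyldimethylsilyl)oxy]-1,3,6-trimethyl-2-(pent-4-yn-1-yl)cyclohex-3-en-1-yl]methyl}-4-(methoxymethoxy)benzoate
Conditions: K2CO3 (cat.), MeOH/THF, 0 °C, short reaction time
Reagents that add atoms: none
Why: Methoxide-mediated protodesilylation removes the alkynyl trimethylsilyl group within minutes, whereas the hindered tetrasubstituted tert-butyldimethylsilyl enol ether, the methyl ester and the acetal are inert on that timescale.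

Step 11
Reactants: 18 methyl 3-{[(1R,2R,6S)-4-[(tert-butyldimethylsilyl)oxy]-1,3,6-trimethyl-2-(pent-4-yn-1-yl)cyclohex-3-en-1-yl]methyl}-4-(methoxymethoxy)benzoate
Product: 19 methyl 4-(methoxymethoxy)-3-{[(1R,2S,4aS,8aR)-1,2,4a-trimethyl-5-methylidene-4-oxodecahydronaphthalen-1-yl]methyl}benzoate
Conditions: Ph3PAuCl (cat.), AgSbF6 (cat.), CH2Cl2/MeOH (10:1), rt → 40 °C
Reagents that add atoms: none
Why: Cationic Ph3PAu+ (monovalent gold, from Ph3PAuCl and AgSbF6) binds the terminal C4≡C11 alkyne as a π-acid, C5 of the silyl enol ether attacks C4 anti to gold, and methanol then takes the silyl group from the silyloxocarbenium ion and protonates the vinyl–gold bond, releasing the C6 ketone, the C4=C11 methylene and the catalyst. This is the silyl enol ether variant of the Conia-ene reaction, a known gold-catalysed exo-dig carbocyclisation that gives α-quaternary ketones bearing an exocyclic alkene. Ring A (C1–C5, C10) closes in the 6-exo-dig mode, favoured over 7-endo attack at C11 because the three-carbon tether reaches the internal alkyne carbon C4 through a chair-like six-membered transition state. The only new stereocentre, C5, is controlled by C10: the tether hangs from the lower face of C10 and can reach only the same face of the adjacent sp2 carbon C5, so C1 and C4 end up cis and the C5 methyl shares a face with H10 (cis-decalin). The step needs carbon attack from C5 alone, which the regiospecifically formed C5=C6 enol ether secures, and it needs cyclisation to outrun methanolysis of the enol ether, which the bulky silyl group and the low methanol content are chosen to ensure.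

Step 12
Reactants: 19 methyl 4-(methoxymethoxy)-3-{[(1R,2S,4aS,8aR)-1,2,4a-trimethyl-5-methylidene-4-oxodecahydronaphthalen-1-yl]methyl}benzoate
Product: 20 methyl 3-{[(1R,2S,4S,4aS,8aR)-4-hydroxy-1,2,4a-trimethyl-5-methylidenedecahydronaphthalen-1-yl]methyl}-4-(methoxymethoxy)benzoate
Conditions: NaBH4, MeOH/THF, 0 °C → rt
Reagents that add atoms: none
Why: Borohydride reduction of the C6 ketone is chemoselective over the aryl ester, and the configuration formed at C6 does not matter because C6 becomes CH2.

Step 13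
Reactants: 20 methyl 3-{[(1R,2S,4S,4aS,8aR)-4-hydroxy-1,2,4a-trimethyl-5-methylidenedecahydronaphthalen-1-yl]methyl}-4-(methoxymethoxy)benzoate
Product: 22 methyl 4-(methoxymethoxy)-3-{[(1R,2S,4S,4aS,8aR)-1,2,4a-trimethyl-5-methylidene-4-{[(methylsulfanyl)carbonothioyl]oxy}decahydronaphthalen-1-yl]methyl}benzoate, via sodium xanthate 21 (not isolated)
Conditions: NaH, CS2, imidazole (cat.), THF, 0 °C → rt; then MeI
Reagents that add atoms: carbon disulfide, S=C=S; iodomethane, CI
Why: Xanthate formation (alkoxide addition to CS2, then S-methylation) is the standard activation of a hindered secondary alcohol for radical deoxygenation.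

Step 14
Reactants: 22 methyl 4-(methoxymethoxy)-3-{[(1R,2S,4S,4aS,8aR)-1,2,4a-trimethyl-5-methylidene-4-{[(methylsulfanyl)carbonothioyl]oxy}decahydronaphthalen-1-yl]methyl}benzoate
Product: 23 methyl 4-(methoxymethoxy)-3-{[(1R,2S,4aS,8aR)-1,2,4a-trimethyl-5-methylidenedecahydronaphthalen-1-yl]methyl}benzoate
Conditions: n-Bu3SnH (0.5 M), AIBN (cat.), PhSeSePh (cat.), PhH, 80 °C
Reagents that add atoms: none
Why: Barton–McCombie deoxygenation (stannyl radical adds to C=S, the C6–O bond fragments, the C6 radical is reduced); concentrated stannane and PhSeH formed from PhSeSePh act as a fast hydrogen-atom relay so that this radical, homoallylic to C4=C11, is quenched before it can close onto the alkene and rearrange.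

Step 15
Reactants: 23 methyl 4-(methoxymethoxy)-3-{[(1R,2S,4aS,8aR)-1,2,4a-trimethyl-5-methylidenedecahydronaphthalen-1-yl]methyl}benzoate
Product: 24 methyl 4-hydroxy-3-{[(1R,2S,4aS,8aR)-1,2,4a-trimethyl-5-methylidenedecahydronaphthalen-1-yl]methyl}benzoate
Conditions: ZnBr2, n-PrSH, CH2Cl2, 0 °C → rt
Reagents that add atoms: none
Why: Lewis acid/thiol acetal cleavage: ZnBr2 activates the methoxymethyl ether and the thiol captures the methoxymethyl cation, which is mild enough to spare the acid-sensitive exocyclic alkene and the ester.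

Compound list
1 | methyl 3-formyl-4-hydroxybenzoate | COC(=O)c1ccc(O)c(C=O)c1 | starting material
2 | methyl 3-formyl-4-(methoxymethoxy)benzoate | COCOc1ccc(C(=O)OC)cc1C=O | intermediate
3 | methyl 3-(hydroxymethyl)-4-(methoxymethoxy)benzoate | COCOc1ccc(C(=O)OC)cc1CO | intermediate
4 | methyl 3-(bromomethyl)-4-(methoxymethoxy)benzoate | COCOc1ccc(C(=O)OC)cc1CBr | intermediate
5 | 2-methylcyclohex-2-en-1-one | CC1=CCCCC1=O | starting material
6 | bromomagnesium (3S)-2,3-dimethylcyclohex-1-en-1-olate | CC1=C(O[Mg]Br)CCC[C@@H]1C | intermediate (not isolated)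
7 | methyl 3-{[(1R,6S)-1,6-dimethyl-2-oxocyclohexyl]methyl}-4-(methoxymethoxy)benzoate | O=C1CCC[C@H](C)[C@@]1(C)Cc2cc(C(=O)OC)ccc2OCOC | intermediate
8 | lithium enolate of 7 (O–Li on C10, C10=C5) | [Li]OC1=CCC[C@H](C)[C@@]1(C)Cc2cc(C(=O)OC)ccc2OCOC | intermediate (not isolated)
9 | methyl 4-(methoxymethoxy)-3-{[(1R,6S)-1,3,6-trimethyl-2-oxocyclohexyl]methyl}benzoate (C5 epimers) | O=C1C(C)CC[C@H](C)[C@@]1(C)Cc2cc(C(=O)OC)ccc2OCOC | intermediate
10 | potassium enolate of 9 (O–K on C10, C10=C5) | [K]OC1=C(C)CC[C@H](C)[C@@]1(C)Cc2cc(C(=O)OC)ccc2OCOC | intermediate (not isolated)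
11 | methyl 4-(methoxymethoxy)-3-{[(1R,6S)-1,3,6-trimethyl-2-(trifluoromethanesulfonyloxy)cyclohex-2-en-1-yl]methyl}benzoate | O=S(=O)(OC1=C(C)CC[C@H](C)[C@@]1(C)Cc2cc(C(=O)OC)ccc2OCOC)C(F)(F)F | intermediate
12 | methyl 4-(methoxymethoxy)-3-{[(1R,6S)-1,3,6-trimethylcyclohex-2-en-1-yl]methyl}benzoate | CC1=C[C@](C)(Cc2cc(C(=O)OC)ccc2OCOC)[C@@H](C)CC1 | intermediate
13 | methyl 4-(methoxymethoxy)-3-{[(1R,6S)-1,3,6-trimethyl-4-oxocyclohex-2-en-1-yl]methyl}benzoate | CC1=C[C@](C)(Cc2cc(C(=O)OC)ccc2OCOC)[C@@H](C)CC1=O | intermediate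
14 | (5-chloropent-1-yn-1-yl)trimethylsilane | C[Si](C)(C)C#CCCCCl | starting material
15 | [5-(trimethylsilyl)pent-4-yn-1-yl]magnesium chloride | C[Si](C)(C)C#CCCC[Mg]Cl | intermediate (not isolated)
16 | chloromagnesium bis[5-(trimethylsilyl)pent-4-yn-1-yl]cuprate | C[Si](C)(C)C#CCCC[Cu-]CCCC#C[Si](C)(C)C.[Mg+]Cl | intermediate (not isolated)
17 | methyl 3-{[(1R,2R,6S)-4-[(tert-butyldimethylsilyl)oxy]-1,3,6-trimethyl-2-[5-(trimethylsilyl)pent-4-yn-1-yl]cyclohex-3-en-1-yl]methyl}-4-(methoxymethoxy)benzoate | C[Si](C)(C)C#CCCC[C@@H]1[C@](C)(Cc2cc(C(=O)OC)ccc2OCOC)[C@@H](C)CC(O[Si](C)(C)C(C)(C)C)=C1C | intermediate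
18 | methyl 3-{[(1R,2R,6S)-4-[(tert-butyldimethylsilyl)oxy]-1,3,6-trimethyl-2-(pent-4-yn-1-yl)cyclohex-3-en-1-yl]methyl}-4-(methoxymethoxy)benzoate | C#CCCC[C@@H]1[C@](C)(Cc2cc(C(=O)OC)ccc2OCOC)[C@@H](C)CC(O[Si](C)(C)C(C)(C)C)=C1C | intermediate (key-step precursor)
19 | methyl 4-(methoxymethoxy)-3-{[(1R,2S,4aS,8aR)-1,2,4a-trimethyl-5-methylidene-4-oxodecahydronaphthalen-1-yl]methyl}benzoate | C=C1CCC[C@@H]2[C@](C)(Cc3cc(C(=O)OC)ccc3OCOC)[C@@H](C)CC(=O)[C@]12C | intermediate (key-step product)
20 | methyl 3-{[(1R,2S,4S,4aS,8aR)-4-hydroxy-1,2,4a-trimethyl-5-methylidenedecahydronaphthalen-1-yl]methyl}-4-(methoxymethoxy)benzoate | C=C1CCC[C@@H]2[C@](C)(Cc3cc(C(=O)OC)ccc3OCOC)[C@@H](C)C[C@H](O)[C@]12C | intermediate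
21 | sodium O-alkyl dithiocarbonate (xanthate salt) of 20 | C=C1CCC[C@@H]2[C@](C)(Cc3cc(C(=O)OC)ccc3OCOC)[C@@H](C)C[C@H](OC(=S)[S-])[C@]12C.[Na+] | intermediate (not isolated)
22 | methyl 4-(methoxymethoxy)-3-{[(1R,2S,4S,4aS,8aR)-1,2,4a-trimethyl-5-methylidene-4-{[(methylsulfanyl)carbonothioyl]oxy}decahydronaphthalen-1-yl]methyl}benzoate | C=C1CCC[C@@H]2[C@](C)(Cc3cc(C(=O)OC)ccc3OCOC)[C@@H](C)C[C@H](OC(=S)SC)[C@]12C | intermediate
23 | methyl 4-(methoxymethoxy)-3-{[(1R,2S,4aS,8aR)-1,2,4a-trimethyl-5-methylidenedecahydronaphthalen-1-yl]methyl}benzoate | C=C1CCC[C@@H]2[C@](C)(Cc3cc(C(=O)OC)ccc3OCOC)[C@@H](C)CC[C@]12C | intermediate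
24 | methyl 4-hydroxy-3-{[(1R,2S,4aS,8aR)-1,2,4a-trimethyl-5-methylidenedecahydronaphthalen-1-yl]methyl}benzoate | C=C1CCC[C@@H]2[C@](C)(Cc3cc(C(=O)OC)ccc3O)[C@@H](C)CC[C@]12C | target

Total step count: 15. Longest linear sequence: 15 steps (1 → 24 through steps 1–15; 12 steps from 5).

Steps most likely to fail

Step 11 (key step). Methanolysis of the silyl enol ether, or methanol addition to the gold-bound alkyne, may outrun the slow C–C bond formation at the crowded C5. The fallback sets out from 18 and replaces catalytic π-acid turnover in a protic medium by a stoichiometric carbomercuration in an aprotic one. HgCl2 with (Me3Si)2NH in CH2Cl2 at rt should deliver, by the same anti 6-exo-dig attack of C5, the (E)-C11-chloromercurio derivative of ketone 19 F1. Brief treatment of this vinylmercurial with NaI and dilute aqueous HCl at 0 °C should cleave the C–Hg bond with retention of the alkene position, and the route is rejoined at 19.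

Step 9. Transfer of the alkyl group to the neopentyl β-carbon C10 may be so slow that 1,2-addition, enolisation or attack on the ester compete, or O-silylation by the bulky chlorosilane may be incomplete. The fallback sets out from 13 and separates addition from silyl choice. Cuprate 16 is added in the presence of Me3SiCl and HMPA at −78 °C (the strongest chlorosilane acceleration) to give the trimethylsilyl enol ether F2. One equivalent of KOt-Bu in THF (−78 → −30 °C) then cleaves the O–SiMe3 bond regiospecifically to the potassium enolate F3, which is silylated on oxygen with t-BuMe2SiCl, and the route is rejoined at 17.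

Step 8. Oxygen may be delivered to the wrong allyl terminus (C10, after allylic shift), or hydrogen abstraction at the benzylic CH2 or the acetal may erode the material. The fallback sets out from 12 and uses a pericyclic sequence that fixes the position of oxygen by mechanism. SeO2 (cat.) with t-BuOOH in CH2Cl2 at rt should react by an ene reaction (selenium to C10, hydrogen from C6) followed by a [2,3]-sigmatropic shift that returns the alkene to C5=C10 and places OH on C6, giving the C6 allylic alcohol F4. MnO2 in CH2Cl2 then oxidises this alcohol, and the route is rejoined at 13.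

Further compounds
F1 | step 11 | methyl 3-{[(1R,2S,4aS,8aR,5E)-5-[(chloromercurio)methylidene]-1,2,4a-trimethyl-4-oxodecahydronaphthalen-1-yl]methyl}-4-(methoxymethoxy)benzoate | Cl[Hg]/C=C1\CCC[C@@H]2[C@](C)(Cc3cc(C(=O)OC)ccc3OCOC)[C@@H](C)CC(=O)[C@]12C
F2 | step 9 | methyl 4-(methoxymethoxy)-3-{[(1R,2R,6S)-1,3,6-trimethyl-4-[(trimethylsilyl)oxy]-2-[5-(trimethylsilyl)pent-4-yn-1-yl]cyclohex-3-en-1-yl]methyl}benzoate | C[Si](C)(C)C#CCCC[C@@H]1[C@](C)(Cc2cc(C(=O)OC)ccc2OCOC)[C@@H](C)CC(O[Si](C)(C)C)=C1C
F3 | step 9 | potassium enolate corresponding to F2 (O–K on C6, C5=C6) | C[Si](C)(C)C#CCCC[C@@H]1[C@](C)(Cc2cc(C(=O)OC)ccc2OCOC)[C@@H](C)CC(O[K])=C1C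
F4 | step 8 | methyl 3-{[(1R,6S)-4-hydroxy-1,3,6-trimethylcyclohex-2-en-1-yl]methyl}-4-(methoxymethoxy)benzoate (C6 epimers) | CC1=C[C@](C)(Cc2cc(C(=O)OC)ccc2OCOC)[C@@H](C)CC1O
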